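The bromopyran is closed at the O–C7 bond (bisabolane numbering: carbocycle C1–C6, pyran O and C7–C11). Alkoxymercuration–demercuration of an acyclic (10S)-bromohydrin that carries a C7 methylene and the (6R)-cyclohexene of limonene forms, in one operation, the pyran ring, the C7 methyl and the C7 stereocentre. The step exploits the pyran chair: C10–Br and the C7 carbocycle are trans-1,4 and both equatorial, so C10 relays its configuration to C7. The precursor is assembled from lithiated (R)-limonene and a glycidate-derived epoxy alcohol; the ring alkene is then turned into the trans-diequatorial C2 bromide and C3 chloride.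

Key step: step 5

Remark: the peracid epoxidation of 12 is assumed to show no useful facial preference, so the route is planned for a mixture from which only the epoxide anti to the C6 substituent is carried on.

Step 1
Reactants: 1 methyl (2S)-oxirane-2-carboxylate (methyl (S)-glycidate)
Product: 3 2-[(2S)-oxiran-2-yl]propan-2-ol, via 1-[(2S)-oxiran-2-yl]ethan-1-one 2 (not isolated)
Conditions: MeMgCl (2.2 equiv), THF, −78 → −20 °C; aq NH4Cl
Reagents that add atoms: methylmagnesium chloride, C[Mg]Cl
Why: Double Grignard addition to the ester should outpace epoxide opening at low temperature, and the oxirane stereocentre (the future C10) is not involved.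

Step 2
Reactants: 4 (R)-limonene; 3 2-[(2S)-oxiran-2-yl]propan-2-ol
Product: 7 (3S)-2-methyl-6-[(1R)-4-methylcyclohex-3-en-1-yl]hept-6-ene-2,3-diol, via 10-lithiolimonene 5 (not isolated), via lithium 2-[(2S)-oxiran-2-yl]propan-2-olate 6 (not isolated)
Conditions: n-BuLi, TMEDA, 4 (excess), 25 °C; then 3 (0.4 equiv), THF, −78 → 0 °C; H2O
Reagents that add atoms: none
Why: Allylic metalation of limonene by n-BuLi/TMEDA occurs at the isopropenyl methyl, and the symmetrical allyllithium (one equivalent first deprotonates the hydroxyl) opens the terminal epoxide at its CH2 carbon in an SN2 reaction, forming C8–C9 without touching C6 or C10.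

Step 3
Reactants: 7 (3S)-2-methyl-6-[(1R)-4-methylcyclohex-3-en-1-yl]hept-6-ene-2,3-diol
Product: 9 (3R)-2,2-dimethyl-3-{3-[(1R)-4-methylcyclohex-3-en-1-yl]but-3-en-1-yl}oxirane, via C10 mesylate 8 (not isolated)
Conditions: MsCl, Et3N, CH2Cl2, −20 °C; then K2CO3, MeOH, 25 °C
Reagents that add atoms: none
Why: Sulfonylation takes the secondary C10 hydroxyl selectively, and the C11 alkoxide then displaces the mesylate in an intramolecular SN2 reaction (Williamson-type epoxide closure), which inverts C10 from S to R.

Step 4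
Reactants: 9 (3R)-2,2-dimethyl-3-{3-[(1R)-4-methylcyclohex-3-en-1-yl]but-3-en-1-yl}oxirane
Product: 10 (3S)-3-bromo-2-methyl-6-[(1R)-4-methylcyclohex-3-en-1-yl]hept-6-en-2-ol
Conditions: Li2NiBr4 (stock solution), THF, 0 → 25 °C; pH 7 buffer
Reagents that add atoms: dilithium tetrabromonickelate, [Li+].[Li+].Br[Ni-2](Br)(Br)Br
Why: Halohydrin formation from an epoxide with a soft bromide source of SN2 character should open the trisubstituted oxirane at the less substituted C10 with a second inversion, returning C10 to S with bromine in place of oxygen and leaving the C11 tertiary alcohol and both alkenes untouched.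

Step 5
Reactants: 10 (3S)-3-bromo-2-methyl-6-[(1R)-4-methylcyclohex-3-en-1-yl]hept-6-en-2-ol
Product: 12 (3S,6R)-3-bromo-2,2,6-trimethyl-6-[(1R)-4-methylcyclohex-3-en-1-yl]oxane, via mercuriomethyl pyran trifluoroacetate 11 (not isolated)
Conditions: Hg(OCOCF3)2 (1.05 equiv), THF, −20 → 0 °C; then NaBH4, aq NaOH, −20 °C
Reagents that add atoms: none
Why: Divalent mercury adds to the less substituted C7=CH2 alkene to give a mercurinium ion, which the C11 hydroxyl opens at the more substituted carbon C7 anti to mercury; NaBH4 then replaces C–Hg by C–H through a radical chain that should leave the secondary C10 bromide alone. The closest known reaction type is the intramolecular alkoxymercuration–demercuration of a hydroxy alkene. The pyran closes in the 6-exo-trig mode by forming the O–C7 bond. The new stereocentre C7 is controlled by C10: in the chair-like closure the C10 bromine sits equatorial, the bulkier cyclohexenyl group takes the equatorial site at C7, and the slimmer CH2Hg group accepts the axial site beside the axial C11 methyl; because the addition is reversible in the presence of the liberated trifluoroacetic acid, the mixture can settle on this trans-1,4 diequatorial (7R) isomer. The step also needs site selectivity between the two alkenes, which the tethered hydroxyl and the lower substitution of the exocyclic alkene should secure, the ring alkene having no internal nucleophile; C6 is safe because no free C7 cation, and so no 1,2-hydride shift, is involved.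

Step 6
Reactants: 12 (3S,6R)-3-bromo-2,2,6-trimethyl-6-[(1R)-4-methylcyclohex-3-en-1-yl]oxane
Product: 13 (1R,4R,6S)-4-[(2R,5S)-5-bromo-2,6,6-trimethyloxan-2-yl]-1-methyl-7-oxabicyclo[4.1.0]heptane (oxygen on the ring face anti to the C6 substituent)
Conditions: mCPBA, NaHCO3, CH2Cl2, 0 °C
Reagents that add atoms: 3-chloroperoxybenzoic acid, OOC(=O)c1cccc(Cl)c1
Why: Prilezhaev epoxidation of the only remaining alkene is stereospecific, but the remote C6 substituent should give little facial bias, so 13 is expected together with its syn diastereomer, which is carried along and removed after step 7.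

Step 7
Reactants: 13 (1R,4R,6S)-4-[(2R,5S)-5-bromo-2,6,6-trimethyloxan-2-yl]-1-methyl-7-oxabicyclo[4.1.0]heptane
Product: 14 (1S,2S,5R)-2-bromo-5-[(2R,5S)-5-bromo-2,6,6-trimethyloxan-2-yl]-2-methylcyclohexan-1-ol (C3–Br and C2–OH both axial)
Conditions: anhydrous HBr (1 equiv), CH2Cl2, −78 °C; NaHCO3; chromatography
Reagents that add atoms: hydrogen bromide, Br
Why: In this acid-mediated epoxide opening the Markovnikov site and the trans-diaxial site coincide at C3, so bromide should enter at the tertiary carbon with inversion (axial, cis to the C6 substituent) and leave an axial C2 hydroxyl; the epoxide is far more basic than the hindered pyran ether, and the syn epoxide gives a constitutional isomer (secondary bromide, tertiary alcohol) that is separated here.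

Step 8
Reactants: 14 (1S,2S,5R)-2-bromo-5-[(2R,5S)-5-bromo-2,6,6-trimethyloxan-2-yl]-2-methylcyclohexan-1-ol
Product: 16 (3S,6R)-3-bromo-6-[(1R,3S,4S)-4-bromo-3-chloro-4-methylcyclohexyl]-2,2,6-trimethyloxane (C2–Cl and C3–Br both axial), via C2 chlorosulfite 15 (not isolated)
Conditions: SOCl2, 2,6-lutidine, CH2Cl2, −40 → 25 °C
Reagents that add atoms: thionyl chloride, O=S(Cl)Cl
Why: In this deoxychlorination with neighbouring-group participation the anti-periplanar axial C3 bromine assists loss of the chlorosulfite to give a bromonium ion on the ring face cis to the C6 substituent, and chloride should reopen it trans-diaxially at C2, so C2 keeps its configuration by double inversion; chloride capture at C3 of the same ion would give 17 directly.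

Step 9
Reactants: 16 (3S,6R)-3-bromo-6-[(1R,3S,4S)-4-bromo-3-chloro-4-methylcyclohexyl]-2,2,6-trimethyloxane
Product: 17 deoxycaespitol, (3S,6R)-3-bromo-6-[(1R,3R,4R)-3-bromo-4-chloro-4-methylcyclohexyl]-2,2,6-trimethyloxane
Conditions: MeCN, CaCO3, 80 °C; chromatography, recovered 16 resubmitted
Reagents that add atoms: none
Why: In this thermal diaxial-to-diequatorial rearrangement of a vicinal dihalide (a dyotropic 1,2-interchange through a halonium–halide ion pair) bromine moves from C3 to C2 and chlorine from C2 to C3, each on its own face with inversion at both carbons, which gives the (2R,3R) trans-diequatorial bromide and chloride with the C3 methyl axial; the equilibrium should be helped by the polar solvent and by the tertiary carbon taking the stronger C–Cl bond.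

Compound list
1 | methyl (2S)-oxirane-2-carboxylate (methyl (S)-glycidate) | COC(=O)[C@@H]1CO1 | starting material
2 | 1-[(2S)-oxiran-2-yl]ethan-1-one | CC(=O)[C@@H]1CO1 | intermediate
3 | 2-[(2S)-oxiran-2-yl]propan-2-ol | CC(C)(O)[C@@H]1CO1 | intermediate
4 | (R)-limonene, (4R)-1-methyl-4-(prop-1-en-2-yl)cyclohex-1-ene | C=C(C)[C@@H]1CCC(C)=CC1 | starting material
5 | 10-lithiolimonene, {2-[(1R)-4-methylcyclohex-3-en-1-yl]prop-2-en-1-yl}lithium | [Li]CC(=C)[C@@H]1CCC(C)=CC1 | intermediate
6 | lithium 2-[(2S)-oxiran-2-yl]propan-2-olate | [Li]OC(C)(C)[C@@H]1CO1 | intermediate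
7 | (3S)-2-methyl-6-[(1R)-4-methylcyclohex-3-en-1-yl]hept-6-ene-2,3-diol | CC(C)(O)[C@@H](O)CCC(=C)[C@@H]1CCC(C)=CC1 | intermediate
8 | (3S)-2-hydroxy-2-methyl-6-[(1R)-4-methylcyclohex-3-en-1-yl]hept-6-en-3-yl methanesulfonate | CC(C)(O)[C@@H](OS(C)(=O)=O)CCC(=C)[C@@H]1CCC(C)=CC1 | intermediate
9 | (3R)-2,2-dimethyl-3-{3-[(1R)-4-methylcyclohex-3-en-1-yl]but-3-en-1-yl}oxirane | CC1(C)O[C@@H]1CCC(=C)[C@@H]1CCC(C)=CC1 | intermediate
10 | (3S)-3-bromo-2-methyl-6-[(1R)-4-methylcyclohex-3-en-1-yl]hept-6-en-2-ol | CC(C)(O)[C@@H](Br)CCC(=C)[C@@H]1CCC(C)=CC1 | intermediate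
11 | {[(2R,5S)-5-bromo-6,6-dimethyl-2-[(1R)-4-methylcyclohex-3-en-1-yl]oxan-2-yl]methyl}mercury trifluoroacetate (divalent mercury) | CC1(C)O[C@@](C[Hg]OC(=O)C(F)(F)F)([C@@H]2CCC(C)=CC2)CC[C@@H]1Br | intermediate
12 | (3S,6R)-3-bromo-2,2,6-trimethyl-6-[(1R)-4-methylcyclohex-3-en-1-yl]oxane | CC1(C)O[C@@](C)([C@@H]2CCC(C)=CC2)CC[C@@H]1Br | intermediate
13 | (1R,4R,6S)-4-[(2R,5S)-5-bromo-2,6,6-trimethyloxan-2-yl]-1-methyl-7-oxabicyclo[4.1.0]heptane | CC1(C)O[C@@](C)([C@@H]2CC[C@@]3(C)O[C@H]3C2)CC[C@@H]1Br | intermediate
14 | (1S,2S,5R)-2-bromo-5-[(2R,5S)-5-bromo-2,6,6-trimethyloxan-2-yl]-2-methylcyclohexan-1-ol | CC1(C)O[C@@](C)([C@@H]2CC[C@](C)(Br)[C@@H](O)C2)CC[C@@H]1Br | intermediate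
15 | (1S,2S,5R)-2-bromo-5-[(2R,5S)-5-bromo-2,6,6-trimethyloxan-2-yl]-2-methylcyclohexyl chlorosulfite | CC1(C)O[C@@](C)([C@@H]2CC[C@](C)(Br)[C@@H](OS(=O)Cl)C2)CC[C@@H]1Br | intermediate
16 | (3S,6R)-3-bromo-6-[(1R,3S,4S)-4-bromo-3-chloro-4-methylcyclohexyl]-2,2,6-trimethyloxane | CC1(C)O[C@@](C)([C@@H]2CC[C@](C)(Br)[C@@H](Cl)C2)CC[C@@H]1Br | intermediate
17 | deoxycaespitol, (3S,6R)-3-bromo-6-[(1R,3R,4R)-3-bromo-4-chloro-4-methylcyclohexyl]-2,2,6-trimethyloxane | CC1(C)O[C@@](C)([C@@H]2CC[C@@](C)(Cl)[C@H](Br)C2)CC[C@@H]1Br | target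

Total step count: 9.
Longest linear sequence: 9 steps (1 to 17 through steps 1–9); (R)-limonene 4 joins at step 2.

Steps most likely to fail

Step 9 (halogen interchange). The equilibrium may stop short of the diequatorial isomer, or the tertiary bromide may lose HBr on heating. Fallback: set out from alkene 12 and add bromine and chlorine in one anti addition with NBS and LiCl in CH2Cl2/MeCN at −20 °C (known alkene bromochlorination). The bromonium ion on the ring face cis to the C6 substituent, opened by chloride at the tertiary C3, gives 17 directly. The ion on the other face gives the trans-diaxial (2S,3S) isomer (3S,6R)-3-bromo-6-[(1R,3S,4S)-3-bromo-4-chloro-4-methylcyclohexyl]-2,2,6-trimethyloxane F1, which is removed by chromatography. The route is rejoined at 17.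

Step 5 (key step). The two faces at C7 may be poorly differentiated, and the radical demercuration may return the alkene or cyclise onto the ring alkene. Fallback: from 10, iodoetherification with I2 and NaHCO3 in MeCN at 0 °C (reversible, 6-exo, same chair preference) gives (2R,5S)-5-bromo-2-(iodomethyl)-6,6-dimethyl-2-[(1R)-4-methylcyclohex-3-en-1-yl]oxane F2. The primary iodide is then reduced in the presence of the secondary bromide with (Me3Si)3SiH and Et3B/air in toluene at −20 °C. The route is rejoined at 12.

Step 8 (bromine-assisted chlorination). The bromonium ion may lose a proton, or chloride may attack bromine and return the alkene, instead of substitution at carbon. Fallback: reach 16 through the other ring epoxide, so that chlorine enters first. From 12, NBS in aqueous acetone gives the trans-diaxial bromohydrin (1S,2S,4R)-2-bromo-4-[(2R,5S)-5-bromo-2,6,6-trimethyloxan-2-yl]-1-methylcyclohexan-1-ol F3. K2CO3 in MeOH closes it to the epoxide syn to the C6 substituent, (1S,4R,6R)-4-[(2R,5S)-5-bromo-2,6,6-trimethyloxan-2-yl]-1-methyl-7-oxabicyclo[4.1.0]heptane F4, which is also the co-product of step 6. LiCl/AcOH in THF opens it trans-diaxially at C2 to the chlorohydrin (1S,2S,4R)-4-[(2R,5S)-5-bromo-2,6,6-trimethyloxan-2-yl]-2-chloro-1-methylcyclohexan-1-ol F5. Me3SiBr in CH2Cl2 at 0 °C then replaces the tertiary hydroxyl by bromide anti to the axial chlorine. The route is rejoined at 16.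

Further compounds
F1 | step 9 | (3S,6R)-3-bromo-6-[(1R,3S,4S)-3-bromo-4-chloro-4-methylcyclohexyl]-2,2,6-trimethyloxane | CC1(C)O[C@@](C)([C@@H]2CC[C@](C)(Cl)[C@@H](Br)C2)CC[C@@H]1Br
F2 | step 5 | (2R,5S)-5-bromo-2-(iodomethyl)-6,6-dimethyl-2-[(1R)-4-methylcyclohex-3-en-1-yl]oxane | CC1(C)O[C@@](CI)([C@@H]2CCC(C)=CC2)CC[C@@H]1Br
F3 | step 8 | (1S,2S,4R)-2-bromo-4-[(2R,5S)-5-bromo-2,6,6-trimethyloxan-2-yl]-1-methylcyclohexan-1-ol | CC1(C)O[C@@](C)([C@@H]2CC[C@](C)(O)[C@@H](Br)C2)CC[C@@H]1Br
F4 | step 8 | (1S,4R,6R)-4-[(2R,5S)-5-bromo-2,6,6-trimethyloxan-2-yl]-1-methyl-7-oxabicyclo[4.1.0]heptane | CC1(C)O[C@@](C)([C@@H]2CC[C@]3(C)O[C@@H]3C2)CC[C@@H]1Br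
F5 | step 8 | (1S,2S,4R)-4-[(2R,5S)-5-bromo-2,6,6-trimethyloxan-2-yl]-2-chloro-1-methylcyclohexan-1-ol | CC1(C)O[C@@](C)([C@@H]2CC[C@](C)(O)[C@@H](Cl)C2)CC[C@@H]1Br
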